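A direct plan would open a decalin at the end: 2-methylcyclohexenone would be taken by copper-catalysed methyl addition/aldol, dehydration, enol triflate vinylation and a Diels–Alder reaction with methyl propiolate to the trans-fused hexahydronaphthalene dienoate A1.
A Heck reaction with 3-bromofuran would give the furyl alkene A2, addition of (R)-2-methylbutanoic acid across it the ester A3, and irradiation of A3 followed by a thermal [1,7]-hydrogen shift the target.
Weak step 1, the catalyst-controlled Markovnikov addition of the carboxylic acid to the furyl alkene A2: no such intermolecular reaction is known, the furylcarbinyl ester re-ionises under the same acid, and C12 would be set late with poor control.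
Weak step 2, the photochemical ring opening of A3 with the [1,7]-hydrogen shift: a light-absorbing product, E/Z triene isomers and a thermal equilibrium would give a mixture to be separated and recycled at the last step.
Weak step 3, the Diels–Alder reaction of a hindered vinylcyclohexene at 130 °C: it must set the quaternary ring-fusion carbon with the right regio- and facial sense, and a base isomerisation then fixes a ring fusion that is destroyed again.

**Retrosynthetic overview**
Numbering: ring C1=C2–C3=C4(CO2Me)–C5(=C19H2)–C6–C7–C8(Me)–C9(Me)(C11)–C10; side chain C11–C12(O-acyl)–3-furyl.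
Key disconnection at C3–C4 with allylic transposition: C19H2=C5–C4(CO2Me)–C3(OH) would arise from an intramolecular chromium-mediated α-allylation of a (Z)-enal (C3) by a γ-bromo enoate (C19–C5=C4), so the ten-membered ring and the exocyclic methylene form together from an open chain; acetate elimination then gives C3=C4.
Chain assembly without protecting groups: C5–C6 by B-alkyl Suzuki coupling, C1=C2 by Z-selective cross-metathesis.
Stereocentres: one catalytic aldol sets C12 (as its epimer) in a temporary δ-lactone, which relays it to C9 (anti cuprate addition) and C8 (anti methylation) in one flask; C12 is then inverted in the Mitsunobu step that installs the ester.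
Ring order: furan bought, the ten-membered carbocycle closed directly with no cyclohexane or decalin before it; no alkene hydroacyloxylation, no photochemistry, no Diels–Alder reaction.

Key step: step 13

Remark: (R)-2-methylbutanoic acid, methyl 4-hydroxybut-2-ynoate and the bis-silyl dienol ether 2 are taken as commercial; the BINOL enantiomer in step 1 is the one that delivers the 5S aldol, assumed to be (S)-BINOL.

Step 1
Reactants: 1 furan-3-carbaldehyde; 2 1-methoxy-1,3-bis(trimethylsilyloxy)buta-1,3-diene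
Product: 4 (6S)-6-(furan-3-yl)oxane-2,4-dione, via methyl (5S)-5-(furan-3-yl)-5-hydroxy-3-oxopentanoate 3 (not isolated)
Conditions: Ti(OiPr)4 (8 mol%), (S)-BINOL (8 mol%), THF, −78 °C → rt; TFA, −78 °C; then K2CO3, MeOH, rt; aq HCl to pH 2
Reagents that add atoms: 1-methoxy-1,3-bis(trimethylsilyloxy)buta-1,3-diene COC(O[Si](C)(C)C)=CC(=C)O[Si](C)(C)C
Why: Catalytic enantioselective vinylogous Mukaiyama aldol reaction (titanium–BINOL control of the aldehyde face sets C12, deliberately as the S epimer, and is the only catalyst-controlled centre of the route), after which the δ-hydroxy-β-keto ester lactonises onto its methyl ester under mild base.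

Step 2
Reactants: 4 (6S)-6-(furan-3-yl)oxane-2,4-dione; 5 trifluoromethanesulfonic anhydride
Product: 6 (6S)-6-(furan-3-yl)-2-oxo-5,6-dihydro-2H-pyran-4-yl trifluoromethanesulfonate
Conditions: Tf2O (1.1 equiv), Et3N, CH2Cl2, −78 °C
Reagents that add atoms: trifluoromethanesulfonic anhydride O=S(=O)(OS(=O)(=O)C(F)(F)F)C(F)(F)F
Why: O-sulfonylation of the stable 4-enol of the cyclic β-keto lactone gives the vinylogous acyl triflate at C9 without touching C12.

Step 3
Reactants: 6 (6S)-6-(furan-3-yl)-2-oxo-5,6-dihydro-2H-pyran-4-yl trifluoromethanesulfonate; 7 allyltributylstannane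
Product: 8 (6S)-6-(furan-3-yl)-4-(prop-2-en-1-yl)-5,6-dihydro-2H-pyran-2-one
Conditions: Pd(PPh3)4 (5 mol%), LiCl (3 equiv), THF, 60 °C
Reagents that add atoms: allyltributylstannane C=CC[Sn](CCCC)(CCCC)CCCC
Why: Stille coupling of the electron-poor enol triflate with allyltributylstannane (LiCl-assisted transmetalation) under neutral conditions puts the future C10–C1 unit on C9 and should not move the skipped double bond into conjugation.

Step 4
Reactants: 8 (6S)-6-(furan-3-yl)-4-(prop-2-en-1-yl)-5,6-dihydro-2H-pyran-2-one; 9 methyllithium; 10 iodomethane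
Product: 12 (3S,4S,6S)-6-(furan-3-yl)-3,4-dimethyl-4-(prop-2-en-1-yl)oxan-2-one, via lithium lactone enolate 11 (not isolated)
Conditions: MeLi (2.4 equiv), CuI (1.2 equiv), Et2O, −40 → 0 °C; then MeI (5 equiv), THF/DMPU, −40 → 0 °C; aq NH4Cl
Reagents that add atoms: methyllithium [Li]C; iodomethane CI
Why: Conjugate addition–enolate alkylation, in which the cuprate should add to C9 axially and anti to the pseudo-equatorial furyl group of the half-chair lactone (the usual 4,6-trans outcome for 6-substituted 5,6-dihydropyran-2-ones) and iodomethane should then enter the enolate at C8 axially, anti to the new axial C9 methyl group, so that the quaternary and the tertiary centre are both set by substrate control.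

Step 5
Reactants: 12 (3S,4S,6S)-6-(furan-3-yl)-3,4-dimethyl-4-(prop-2-en-1-yl)oxan-2-one
Product: 13 (3S,4S,6S)-6-(furan-3-yl)-3,4-dimethyl-4-(prop-2-en-1-yl)oxan-2-ol (anomers)
Conditions: DIBAL-H (1.1 equiv), CH2Cl2, −78 °C; Rochelle salt
Reagents that add atoms: none
Why: DIBAL-H half-reduction of a δ-lactone, which stops at the tetrahedral aluminium hemiacetal at −78 °C and leaves C8, C9 and C12 untouched.

Step 6
Reactants: 13 (3S,4S,6S)-6-(furan-3-yl)-3,4-dimethyl-4-(prop-2-en-1-yl)oxan-2-ol; 14 methyltriphenylphosphonium bromide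
Product: 15 (1S,3S)-3-[(2R)-but-3-en-2-yl]-1-(furan-3-yl)-3-methylhex-5-en-1-ol
Conditions: Ph3PCH3Br (3 equiv), KOtBu (2.9 equiv), THF, 0 °C → rt
Reagents that add atoms: methyltriphenylphosphonium bromide C[P+](c1ccccc1)(c1ccccc1)c1ccccc1.[Br-]
Why: Wittig methylenation of the open hydroxy-aldehyde form of the lactol gives the C7=C6 vinyl group and frees the C12 hydroxyl, and C8 should survive because the hindered α-branched aldehyde reacts with the small ylide faster than it enolises.

Step 7
Reactants: 15 (1S,3S)-3-[(2R)-but-3-en-2-yl]-1-(furan-3-yl)-3-methylhex-5-en-1-ol; 16 (2R)-2-methylbutanoic acid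
Product: 17 (1R,3S)-3-[(2R)-but-3-en-2-yl]-1-(furan-3-yl)-3-methylhex-5-en-1-yl (2R)-2-methylbutanoate
Conditions: 16 (1.5 equiv), PPh3, DIAD, toluene, −20 °C → rt
Reagents that add atoms: (2R)-2-methylbutanoic acid CC[C@@H](C)C(=O)O
Why: Mitsunobu esterification, in which the carboxylate displaces the oxyphosphonium group in an SN2 step, inverts C12 from S to the required R and installs the (R)-2-methylbutanoate in the same operation without enolising the acid.

Step 8
Reactants: 17 (1R,3S)-3-[(2R)-but-3-en-2-yl]-1-(furan-3-yl)-3-methylhex-5-en-1-yl (2R)-2-methylbutanoate; 18 (2Z)-but-2-ene-1,4-diol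
Product: 19 (1R,3S,5Z)-3-[(2R)-but-3-en-2-yl]-1-(furan-3-yl)-7-hydroxy-3-methylhept-5-en-1-yl (2R)-2-methylbutanoate
Conditions: 18 (3 equiv), Ru(SIMes)(=CH-C6H4-2-OiPr)(3,6-dichlorobenzene-1,2-dithiolate) (5 mol%), THF, 22 °C
Reagents that add atoms: (2Z)-but-2-ene-1,4-diol OC/C=C\CO
Why: Z-selective (stereoretentive) cross-metathesis with the ruthenium dithiolate catalyst should engage only the unhindered allyl group, since the other vinyl group is α-branched and flanked by the quaternary carbon, and deliver the (Z)-C1=C2 allylic alcohol directly.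

Step 9
Reactants: 20 methyl 4-hydroxybut-2-ynoate; 21 sodium iodide
Product: 22 methyl (2Z)-4-hydroxy-3-iodobut-2-enoate
Conditions: NaI (1.5 equiv), AcOH, 25–40 °C
Reagents that add atoms: sodium iodide [Na+].[I-]
Why: Anti hydroiodination of an ynoate (conjugate addition of iodide, then protonation trans to iodine) gives the (Z)-β-iodo enoate whose hydroxymethyl group is trans to the ester and therefore cannot lactonise.

Step 10
Reactants: 19 (1R,3S,5Z)-3-[(2R)-but-3-en-2-yl]-1-(furan-3-yl)-7-hydroxy-3-methylhept-5-en-1-yl (2R)-2-methylbutanoate; 22 methyl (2Z)-4-hydroxy-3-iodobut-2-enoate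
Product: 24 methyl (2E,6R,7S,9Z)-7-[(2R)-2-(furan-3-yl)-2-{[(2R)-2-methylbutanoyl]oxy}ethyl]-11-hydroxy-3-(hydroxymethyl)-6,7-dimethylundeca-2,9-dienoate, via B-alkyl-9-BBN adduct 23 (not isolated)
Conditions: 9-BBN (2.3 equiv), THF, rt; then 22, Pd(dppf)Cl2 (5 mol%), AsPh3 (10 mol%), aq K3PO4, DMF, rt
Reagents that add atoms: methyl (2Z)-4-hydroxy-3-iodobut-2-enoate COC(=O)/C=C(\I)CO
Why: Anti-Markovnikov hydroboration of the only terminal alkene with 9-BBN (the Z-disubstituted alkene, furan and esters react far more slowly) followed by B-alkyl Suzuki–Miyaura coupling with the β-iodo enoate, with retention of alkene geometry, forms the C5–C6 bond.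

Step 11
Reactants: 24 methyl (2E,6R,7S,9Z)-7-[(2R)-2-(furan-3-yl)-2-{[(2R)-2-methylbutanoyl]oxy}ethyl]-11-hydroxy-3-(hydroxymethyl)-6,7-dimethylundeca-2,9-dienoate
Product: 25 methyl (2E,6R,7S,9Z)-7-[(2R)-2-(furan-3-yl)-2-{[(2R)-2-methylbutanoyl]oxy}ethyl]-3-(hydroxymethyl)-6,7-dimethyl-11-oxoundeca-2,9-dienoate
Conditions: MnO2 (15 equiv), CH2Cl2, 0 °C
Reagents that add atoms: none
Why: Allylic oxidation with MnO2 is expected to be much faster for the electron-rich (Z)-allylic alcohol than for the hydroxymethyl group on the electron-poor enoate, giving the (Z)-enal without isomerisation at 0 °C.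

Step 12
Reactants: 25 methyl (2E,6R,7S,9Z)-7-[(2R)-2-(furan-3-yl)-2-{[(2R)-2-methylbutanoyl]oxy}ethyl]-3-(hydroxymethyl)-6,7-dimethyl-11-oxoundeca-2,9-dienoate; 26 lithium bromide
Product: 27 methyl (2E,6R,7S,9Z)-3-(bromomethyl)-7-[(2R)-2-(furan-3-yl)-2-{[(2R)-2-methylbutanoyl]oxy}ethyl]-6,7-dimethyl-11-oxoundeca-2,9-dienoate
Conditions: MsCl (1.3 equiv), 2,4,6-collidine, LiBr (5 equiv), DMF, 0 °C
Reagents that add atoms: lithium bromide [Li+].[Br-]
Why: Mesylation and in situ SN2 displacement by bromide converts the remaining allylic alcohol into the allylic bromide under conditions that are neither basic nor oxidising enough to touch the (Z)-enal.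

Step 13
Reactants: 27 methyl (2E,6R,7S,9Z)-3-(bromomethyl)-7-[(2R)-2-(furan-3-yl)-2-{[(2R)-2-methylbutanoyl]oxy}ethyl]-6,7-dimethyl-11-oxoundeca-2,9-dienoate
Product: 29 methyl (3Z,6S,7R)-6-[(2R)-2-(furan-3-yl)-2-{[(2R)-2-methylbutanoyl]oxy}ethyl]-2-hydroxy-6,7-dimethyl-10-methylidenecyclodec-3-ene-1-carboxylate (mixture at C1 and C2), via allylchromium dichloride 28 (not isolated)
Conditions: CrCl2 (8 equiv), THF, 25 °C, syringe-pump addition of 27 over 12 h, final 2 mM
Reagents that add atoms: none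
Why: Two equivalents of divalent chromium reduce the allylic bromide to an allylchromium (chromium dienolate) species that adds to the aldehyde through a six-membered cyclic transition state at its γ-carbon C4, so the C3–C4 bond forms while the double bond shifts to C5=C19 and becomes the exocyclic methylene. The closest known reaction types are Nozaki–Hiyama allylation macrocyclisations that close ten-membered carbocycles and the α-selective chromium-mediated (vinylogous Reformatsky) addition of 4-bromo-2-enoates to aldehydes. The ten-membered carbocycle closes by intramolecular 1,2-addition under high dilution, helped by the (Z)-C1=C2 turn and the quaternary C9. The new centres C3 and C4 need no control because both are erased in step 14, and C8, C9, C12 and the acyl centre are not involved. The step needs α- over γ-attack (ten- rather than twelve-membered ring), which the closed transition state with chromium on the primary carbon or on oxygen secures, and 1,2- over 1,4-addition to the enal, which is normal for allylchromium reagents. The two esters and the furan are tolerated by organochromium reagents.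

Step 14
Reactants: 29 methyl (3Z,6S,7R)-6-[(2R)-2-(furan-3-yl)-2-{[(2R)-2-methylbutanoyl]oxy}ethyl]-2-hydroxy-6,7-dimethyl-10-methylidenecyclodec-3-ene-1-carboxylate
Product: 31 methyl (1E,3Z,6S,7R)-6-[(2R)-2-(furan-3-yl)-2-{[(2R)-2-methylbutanoyl]oxy}ethyl]-6,7-dimethyl-10-methylidenecyclodeca-1,3-diene-1-carboxylate (CNP0305973.1), via secondary acetate 30 (not isolated)
Conditions: Ac2O, Et3N, DMAP (cat.), CH2Cl2, 0 °C; then DBU (2 equiv), 0 °C → rt
Reagents that add atoms: none
Why: Acetylation and E1cB elimination of the β-acetoxy ester (the C4 hydrogen is α to the ester and allylic) should give the C3=C4 bond with the ester anti to C2, which is both the usual geometry of such eliminations and the less strained ring-cis arrangement of a cyclodeca-1,3-diene.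

**Compound list**
1 | furan-3-carbaldehyde | O=Cc1ccoc1 | starting material
2 | 1-methoxy-1,3-bis(trimethylsilyloxy)buta-1,3-diene | COC(O[Si](C)(C)C)=CC(=C)O[Si](C)(C)C | starting material
3 | methyl (5S)-5-(furan-3-yl)-5-hydroxy-3-oxopentanoate | COC(=O)CC(=O)C[C@H](O)c1ccoc1 | intermediate
4 | (6S)-6-(furan-3-yl)oxane-2,4-dione | O=C1CC(=O)C[C@@H](c2ccoc2)O1 | intermediate
5 | trifluoromethanesulfonic anhydride | O=S(=O)(OS(=O)(=O)C(F)(F)F)C(F)(F)F | starting material
6 | (6S)-6-(furan-3-yl)-2-oxo-5,6-dihydro-2H-pyran-4-yl trifluoromethanesulfonate | O=C1C=C(OS(=O)(=O)C(F)(F)F)C[C@@H](c2ccoc2)O1 | intermediate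
7 | allyltributylstannane | C=CC[Sn](CCCC)(CCCC)CCCC | starting material
8 | (6S)-6-(furan-3-yl)-4-(prop-2-en-1-yl)-5,6-dihydro-2H-pyran-2-one | O=C1C=C(CC=C)C[C@@H](c2ccoc2)O1 | intermediate
9 | methyllithium | [Li]C | starting material
10 | iodomethane | CI | starting material
11 | lithium (4S,6S)-6-(furan-3-yl)-4-methyl-4-(prop-2-en-1-yl)-5,6-dihydro-4H-pyran-2-olate | [Li]OC1=C[C@](C)(C[C@H](O1)c2ccoc2)CC=C | intermediate
12 | (3S,4S,6S)-6-(furan-3-yl)-3,4-dimethyl-4-(prop-2-en-1-yl)oxan-2-one | O=C1[C@@H](C)[C@](C)(C[C@H](O1)c2ccoc2)CC=C | intermediate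
13 | (3S,4S,6S)-6-(furan-3-yl)-3,4-dimethyl-4-(prop-2-en-1-yl)oxan-2-ol (anomers) | OC1[C@@H](C)[C@](C)(C[C@H](O1)c2ccoc2)CC=C | intermediate
14 | methyltriphenylphosphonium bromide | C[P+](c1ccccc1)(c1ccccc1)c1ccccc1.[Br-] | starting material
15 | (1S,3S)-3-[(2R)-but-3-en-2-yl]-1-(furan-3-yl)-3-methylhex-5-en-1-ol | C=C[C@@H](C)[C@](C)(C[C@H](O)c1ccoc1)CC=C | intermediate
16 | (2R)-2-methylbutanoic acid | CC[C@@H](C)C(=O)O | starting material
17 | (1R,3S)-3-[(2R)-but-3-en-2-yl]-1-(furan-3-yl)-3-methylhex-5-en-1-yl (2R)-2-methylbutanoate | C=C[C@@H](C)[C@](C)(C[C@@H](OC(=O)[C@H](C)CC)c1ccoc1)CC=C | intermediate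
18 | (2Z)-but-2-ene-1,4-diol | OC/C=C\CO | starting material
19 | (1R,3S,5Z)-3-[(2R)-but-3-en-2-yl]-1-(furan-3-yl)-7-hydroxy-3-methylhept-5-en-1-yl (2R)-2-methylbutanoate | C=C[C@@H](C)[C@](C)(C[C@@H](OC(=O)[C@H](C)CC)c1ccoc1)C/C=C\CO | intermediate
20 | methyl 4-hydroxybut-2-ynoate | COC(=O)C#CCO | starting material
21 | sodium iodide | [Na+].[I-] | starting material
22 | methyl (2Z)-4-hydroxy-3-iodobut-2-enoate | COC(=O)/C=C(\I)CO | intermediate
23 | B-alkyl-9-borabicyclo[3.3.1]nonane from hydroboration of the vinyl group of 19 (hydroxyl as its 9-BBN borinate) | B1(C2CCCC1CCC2)CC[C@@H](C)[C@](C)(C[C@@H](OC(=O)[C@H](C)CC)c3ccoc3)C/C=C\COB4C5CCCC4CCC5 | intermediate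
24 | methyl (2E,6R,7S,9Z)-7-[(2R)-2-(furan-3-yl)-2-{[(2R)-2-methylbutanoyl]oxy}ethyl]-11-hydroxy-3-(hydroxymethyl)-6,7-dimethylundeca-2,9-dienoate | COC(=O)/C=C(/CO)CC[C@@H](C)[C@](C)(C[C@@H](OC(=O)[C@H](C)CC)c1ccoc1)C/C=C\CO | intermediate
25 | methyl (2E,6R,7S,9Z)-7-[(2R)-2-(furan-3-yl)-2-{[(2R)-2-methylbutanoyl]oxy}ethyl]-3-(hydroxymethyl)-6,7-dimethyl-11-oxoundeca-2,9-dienoate | COC(=O)/C=C(/CO)CC[C@@H](C)[C@](C)(C[C@@H](OC(=O)[C@H](C)CC)c1ccoc1)C/C=C\C=O | intermediate
26 | lithium bromide | [Li+].[Br-] | starting material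
27 | methyl (2E,6R,7S,9Z)-3-(bromomethyl)-7-[(2R)-2-(furan-3-yl)-2-{[(2R)-2-methylbutanoyl]oxy}ethyl]-6,7-dimethyl-11-oxoundeca-2,9-dienoate | COC(=O)/C=C(/CBr)CC[C@@H](C)[C@](C)(C[C@@H](OC(=O)[C@H](C)CC)c1ccoc1)C/C=C\C=O | intermediate
28 | allylchromium dichloride derived from 27 (chromium on C19) | COC(=O)/C=C(/C[Cr](Cl)Cl)CC[C@@H](C)[C@](C)(C[C@@H](OC(=O)[C@H](C)CC)c1ccoc1)C/C=C\C=O | intermediate
29 | methyl (3Z,6S,7R)-6-[(2R)-2-(furan-3-yl)-2-{[(2R)-2-methylbutanoyl]oxy}ethyl]-2-hydroxy-6,7-dimethyl-10-methylidenecyclodec-3-ene-1-carboxylate (mixture at C1 and C2) | C=C1CC[C@@H](C)[C@](C)(C[C@@H](OC(=O)[C@H](C)CC)c2ccoc2)C/C=C\C(O)C1C(=O)OC | intermediate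
30 | methyl (3Z,6S,7R)-2-acetoxy-6-[(2R)-2-(furan-3-yl)-2-{[(2R)-2-methylbutanoyl]oxy}ethyl]-6,7-dimethyl-10-methylidenecyclodec-3-ene-1-carboxylate | C=C1CC[C@@H](C)[C@](C)(C[C@@H](OC(=O)[C@H](C)CC)c2ccoc2)C/C=C\C(OC(C)=O)C1C(=O)OC | intermediate
31 | methyl (1E,3Z,6S,7R)-6-[(2R)-2-(furan-3-yl)-2-{[(2R)-2-methylbutanoyl]oxy}ethyl]-6,7-dimethyl-10-methylidenecyclodeca-1,3-diene-1-carboxylate (CNP0305973.1) | C=C1CC[C@@H](C)[C@](C)(C[C@@H](OC(=O)[C@H](C)CC)c2ccoc2)C/C=C\C=C/1C(=O)OC | target

**Step count and risks**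
Total step count: 14. Longest linear sequence: 13 (steps 1–8 and 10–14; step 9 is a one-step side branch).

Steps most likely to fail:

1. Step 13, ring closure. Intermolecular coupling, reduction or Z-to-E isomerisation of the enal by chromium salts, or attack through C19 (twelve-membered ring), may outrun the slow ten-membered closure. The fallback would set out from 25 and make the nucleophile catalytically instead of from a bromide. The hydroxymethyl group would be converted with methyl chloroformate and pyridine into the allylic carbonate methyl (2E,6R,7S,9Z)-7-[(2R)-2-(furan-3-yl)-2-{[(2R)-2-methylbutanoyl]oxy}ethyl]-3-{[(methoxycarbonyl)oxy]methyl}-6,7-dimethyl-11-oxoundeca-2,9-dienoate F1. Pd(PPh3)4 (cat.) and Et2Zn in THF at high dilution would then ionise it to a π-allylpalladium complex and transmetalate it to an allylzinc (zinc dienolate), present only in low stationary concentration and with no excess reducing metal near the enal. This species would add to the aldehyde at C4, a mode with precedent for ten-membered carbocycles, and the route would be rejoined at 29.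

2. Step 7, Mitsunobu inversion. The activated furyl carbinol may ionise (SN1), which would erode the inversion, or eliminate to the furyl alkene. The fallback would set out from 15 and oxidise it with MnO2 to the ketone (3S)-3-[(2R)-but-3-en-2-yl]-1-(furan-3-yl)-3-methylhex-5-en-1-one F2. Asymmetric transfer hydrogenation with RuCl(p-cymene)[(R,R)-TsDPEN] and HCO2H/Et3N (the catalyst enantiomer expected to give the 1R carbinol of an aryl alkyl ketone) would give (1R,3S)-3-[(2R)-but-3-en-2-yl]-1-(furan-3-yl)-3-methylhex-5-en-1-ol F3 under reagent control. Acylation with 16 (EDC, DMAP cat., 0 °C) with retention would rejoin the route at 17.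

3. Step 11, selective oxidation. The hydroxymethyl group on the enoate may be oxidised as well, or the (Z)-enal may isomerise on the oxidant surface. The fallback would set out from 19 and differentiate the two alcohols by protection. Silylation with TBSCl and imidazole would give (1R,3S,5Z)-3-[(2R)-but-3-en-2-yl]-7-[(tert-butyldimethylsilyl)oxy]-1-(furan-3-yl)-3-methylhept-5-en-1-yl (2R)-2-methylbutanoate F4. Hydroboration and Suzuki coupling with 22 as in step 10 would give methyl (2E,6R,7S,9Z)-11-[(tert-butyldimethylsilyl)oxy]-7-[(2R)-2-(furan-3-yl)-2-{[(2R)-2-methylbutanoyl]oxy}ethyl]-3-(hydroxymethyl)-6,7-dimethylundeca-2,9-dienoate F5. MsCl, collidine and LiBr would give methyl (2E,6R,7S,9Z)-3-(bromomethyl)-11-[(tert-butyldimethylsilyl)oxy]-7-[(2R)-2-(furan-3-yl)-2-{[(2R)-2-methylbutanoyl]oxy}ethyl]-6,7-dimethylundeca-2,9-dienoate F6. HF·pyridine would free methyl (2E,6R,7S,9Z)-3-(bromomethyl)-7-[(2R)-2-(furan-3-yl)-2-{[(2R)-2-methylbutanoyl]oxy}ethyl]-11-hydroxy-6,7-dimethylundeca-2,9-dienoate F7, and Dess–Martin periodinane with NaHCO3 would rejoin the route at 27.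

**Further compounds**
F1 | step 13 | methyl (2E,6R,7S,9Z)-7-[(2R)-2-(furan-3-yl)-2-{[(2R)-2-methylbutanoyl]oxy}ethyl]-3-{[(methoxycarbonyl)oxy]methyl}-6,7-dimethyl-11-oxoundeca-2,9-dienoate | COC(=O)/C=C(/COC(=O)OC)CC[C@@H](C)[C@](C)(C[C@@H](OC(=O)[C@H](C)CC)c1ccoc1)C/C=C\C=O
F2 | step 7 | (3S)-3-[(2R)-but-3-en-2-yl]-1-(furan-3-yl)-3-methylhex-5-en-1-one | C=C[C@@H](C)[C@](C)(CC(=O)c1ccoc1)CC=C
F3 | step 7 | (1R,3S)-3-[(2R)-but-3-en-2-yl]-1-(furan-3-yl)-3-methylhex-5-en-1-ol | C=C[C@@H](C)[C@](C)(C[C@@H](O)c1ccoc1)CC=C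
F4 | step 11 | (1R,3S,5Z)-3-[(2R)-but-3-en-2-yl]-7-[(tert-butyldimethylsilyl)oxy]-1-(furan-3-yl)-3-methylhept-5-en-1-yl (2R)-2-methylbutanoate | C=C[C@@H](C)[C@](C)(C[C@@H](OC(=O)[C@H](C)CC)c1ccoc1)C/C=C\CO[Si](C)(C)C(C)(C)C
F5 | step 11 | methyl (2E,6R,7S,9Z)-11-[(tert-butyldimethylsilyl)oxy]-7-[(2R)-2-(furan-3-yl)-2-{[(2R)-2-methylbutanoyl]oxy}ethyl]-3-(hydroxymethyl)-6,7-dimethylundeca-2,9-dienoate | COC(=O)/C=C(/CO)CC[C@@H](C)[C@](C)(C[C@@H](OC(=O)[C@H](C)CC)c1ccoc1)C/C=C\CO[Si](C)(C)C(C)(C)C
F6 | step 11 | methyl (2E,6R,7S,9Z)-3-(bromomethyl)-11-[(tert-butyldimethylsilyl)oxy]-7-[(2R)-2-(furan-3-yl)-2-{[(2R)-2-methylbutanoyl]oxy}ethyl]-6,7-dimethylundeca-2,9-dienoate | COC(=O)/C=C(/CBr)CC[C@@H](C)[C@](C)(C[C@@H](OC(=O)[C@H](C)CC)c1ccoc1)C/C=C\CO[Si](C)(C)C(C)(C)C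
F7 | step 11 | methyl (2E,6R,7S,9Z)-3-(bromomethyl)-7-[(2R)-2-(furan-3-yl)-2-{[(2R)-2-methylbutanoyl]oxy}ethyl]-11-hydroxy-6,7-dimethylundeca-2,9-dienoate | COC(=O)/C=C(/CBr)CC[C@@H](C)[C@](C)(C[C@@H](OC(=O)[C@H](C)CC)c1ccoc1)C/C=C\CO
A1 | direct plan | methyl (4aR,5S,6R,8aR)-5-ethenyl-5,6,8a-trimethyl-4a,5,6,7,8,8a-hexahydronaphthalene-1-carboxylate | C[C@@]12CC[C@@H](C)[C@](C)(C=C)[C@H]1C=CC=C2C(=O)OC
A2 | direct plan | methyl (4aR,5R,6R,8aR)-5-[(E)-2-(furan-3-yl)ethenyl]-5,6,8a-trimethyl-4a,5,6,7,8,8a-hexahydronaphthalene-1-carboxylate | C[C@@]12CC[C@@H](C)[C@](C)(/C=C/c3ccoc3)[C@H]1C=CC=C2C(=O)OC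
A3 | direct plan | methyl (4aR,5S,6R,8aR)-5-[(2R)-2-(furan-3-yl)-2-{[(2R)-2-methylbutanoyl]oxy}ethyl]-5,6,8a-trimethyl-4a,5,6,7,8,8a-hexahydronaphthalene-1-carboxylate | C[C@@]12CC[C@@H](C)[C@](C)(C[C@@H](OC(=O)[C@H](C)CC)c3ccoc3)[C@H]1C=CC=C2C(=O)OC
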